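**Retrosynthetic overview**
1. Target ⇐ myristoylation of lutein 3'-palmitate ⇐ Wittig union (C7'=C8') of a C30 phosphonium salt carrying the β ring with a C10 ε-ring aldehyde that already bears the palmitate.
2. C30 salt ⇐ crocetindial + C10 β-ring phosphonium salt (C7=C8 Wittig, then reduction and salt formation).
3. Both C10 ring units ⇐ the two C1 epimers of one (4S)-4-hydroxy-2,6,6-trimethylcyclohex-2-ene-1-carbaldehyde: the cis epimer gives the ε ring (Mitsunobu inversion with palmitic acid); the trans epimer gives the β ring (double-bond migration erases C1).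
4. Epimer pair ⇐ one catalyst-controlled CBS reduction of a racemic bis(enone ester) ⇐ twofold Robinson annulation of ethylene glycol bis(acetoacetate) with mesityl oxide.
5. Ring order: both six-membered carbocycles are closed together in that annulation (step 2); no ring is formed afterwards.

Assumption: all-E crocetindial is taken as a purchasable building block, and all polyene operations are run under argon in dim light.

**Route**

Step 1
Reactants: 1 ethylene glycol; 2 2,2,6-trimethyl-4H-1,3-dioxin-4-one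
Product: 3 ethane-1,2-diyl bis(3-oxobutanoate)
Conditions: 2 (2.1 equiv), xylene, 140 °C, acetone distilled off
Reagents that add atoms: none
Why: Thermolysis of the dioxinone (retro-hetero-Diels–Alder) releases acetylketene, which acylates both hydroxyl groups (acetoacetylation); no stereocentre is involved.

Step 2
Reactants: 3 ethane-1,2-diyl bis(3-oxobutanoate); 4 mesityl oxide
Product: 6 ethane-1,2-diyl bis(2,6,6-trimethyl-4-oxocyclohex-2-ene-1-carboxylate) (all C1 stereoisomers), via bis-Michael adduct 5 (not isolated)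
Conditions: 4 (5 equiv), ZnCl2 (30 mol %), toluene, reflux, Dean–Stark trap, 48 h
Reagents that add atoms: none
Why: Twofold Robinson annulation, in which Michael addition of each acetoacetate CH to the β-carbon of mesityl oxide is followed by intramolecular aldol condensation of the mesityl methyl ketone onto the acetoacetyl ketone, closes both carbocycles of the later β and ε rings in one operation, and C1 of each ring is left racemic on purpose.

Step 3
Reactants: 6 ethane-1,2-diyl bis(2,6,6-trimethyl-4-oxocyclohex-2-ene-1-carboxylate)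
Product: 7 ethane-1,2-diyl bis[(4S)-4-hydroxy-2,6,6-trimethylcyclohex-2-ene-1-carboxylate] (C1 epimer mixture)
Conditions: (R)-1-methyl-3,3-diphenyltetrahydro-1H,3H-pyrrolo[1,2-c][1,3,2]oxazaborole (20 mol % per ketone), catecholborane (3 equiv), toluene, −78 → −40 °C; MeOH quench
Reagents that add atoms: none
Why: Corey–Bakshi–Shibata reduction with the alkenyl arm as the large group (a model prediction to be confirmed by Mosher analysis) gives the 4S carbinol on both rings whatever the untouched racemic C1 centre is, so cis-(1R,4S) and trans-(1S,4S) ring units form 1:1, one for each ring type of the target.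

Step 4
Reactants: 7 ethane-1,2-diyl bis[(4S)-4-hydroxy-2,6,6-trimethylcyclohex-2-ene-1-carboxylate]
Product: 8 (1R,4S)-4-hydroxy-2,6,6-trimethylcyclohex-2-ene-1-carbaldehyde (cis epimer) and 9 (1S,4S)-4-hydroxy-2,6,6-trimethylcyclohex-2-ene-1-carbaldehyde (trans epimer); both isolated
Conditions: i-Bu2AlH (6 equiv), CH2Cl2, −78 °C, 2 h; MeOH, then aqueous KNaC4H4O6; SiO2 separation of the epimers
Reagents that add atoms: none
Why: Partial reduction of the hindered esters stops at the aluminium hemiacetal at −78 °C, which collapses to the aldehyde on work-up and releases the glycol tether; no stereocentre is touched and the two C1 epimers are separable diastereomers.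

Step 5
Reactants: 8 (1R,4S)-4-hydroxy-2,6,6-trimethylcyclohex-2-ene-1-carbaldehyde; 10 palmitic acid
Product: 11 (1R,4R)-4-formyl-3,5,5-trimethylcyclohex-2-en-1-yl hexadecanoate
Conditions: PPh3 (1.5 equiv), diisopropyl azodicarboxylate (1.5 equiv), toluene, −20 → 0 °C
Reagents that add atoms: none
Why: Mitsunobu esterification, in which palmitate displaces the allylic oxyphosphonium ion by SN2, inverts C4 from S to R and gives the trans 1,4-relationship that equals 3'R,6'R of the ε ring.

Step 6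
Reactants: 9 (1S,4S)-4-hydroxy-2,6,6-trimethylcyclohex-2-ene-1-carbaldehyde
Product: 14 {[(4R)-4-hydroxy-2,6,6-trimethylcyclohex-1-en-1-yl]methyl}triphenylphosphonium bromide, via conjugated hydroxy enal 12 (not isolated), via allylic diol 13 (not isolated)
Conditions: KOH (10 mol %), MeOH, 20 °C, 1 h; NaBH4 (0.6 equiv), 0 °C; PPh3·HBr (2 equiv), 20 °C, 16 h; recrystallised from MeCN/EtOAc
Reagents that add atoms: triphenylphosphine hydrobromide, [Br-].c1ccc(cc1)[PH+](c1ccccc1)c1ccccc1
Why: Base-mediated migration of the β,γ-double bond into conjugation with the aldehyde erases C1 while the carbinol centre is untouched (now designated 4R, the 3R centre of the β ring), NaBH4 then reduces the enal 1,2, and PPh3·HBr converts only the primary allylic alcohol into the phosphonium salt through its allyl cation.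

Step 7
Reactants: 14 {[(4R)-4-hydroxy-2,6,6-trimethylcyclohex-1-en-1-yl]methyl}triphenylphosphonium bromide; 15 crocetindial
Product: 17 (3R)-3-hydroxy-8'-apo-β-caroten-8'-al (all-E; β-citraurin), via ylide 16 (not isolated)
Conditions: 15 (3 equiv), NaOMe (1.1 equiv), CH2Cl2/MeOH, 0 → 20 °C; excess 15 recovered on SiO2; then heptane, 80 °C
Reagents that add atoms: none
Why: Wittig olefination of the semi-stabilised allylic ylide with a threefold excess of the symmetrical dialdehyde gives the mono-adduct and forms C7=C8, whose E geometry is secured by thermal equilibration because the 7Z isomer is sterically strained.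

Step 8
Reactants: 17 (3R)-3-hydroxy-8'-apo-β-caroten-8'-al
Product: 19 [(3R)-3-hydroxy-8'-apo-β-caroten-8'-yl]triphenylphosphonium bromide (all-E), via C30 allylic alcohol 18 (not isolated)
Conditions: NaBH4 (0.5 equiv), THF/MeOH, 0 °C; then PPh3·HBr (1.8 equiv), 20 °C, dark
Reagents that add atoms: triphenylphosphine hydrobromide, [Br-].c1ccc(cc1)[PH+](c1ccccc1)c1ccccc1
Why: NaBH4 reduces only the aldehyde, and PPh3·HBr converts the resulting polyenyl allylic alcohol into the Wittig salt by SN1 attack at the terminal carbon of the delocalised cation, while the secondary ring alcohol stays inert.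

Step 9
Reactants: 19 [(3R)-3-hydroxy-8'-apo-β-caroten-8'-yl]triphenylphosphonium bromide; 11 (1R,4R)-4-formyl-3,5,5-trimethylcyclohex-2-en-1-yl hexadecanoate
Product: 21 (3R,3'R,6'R)-3-hydroxy-β,ε-caroten-3'-yl hexadecanoate (all-E; lutein 3'-palmitate), via ylide 20 (not isolated)
Conditions: 1,2-epoxybutane/toluene (1:1), 70 °C, 16 h; then I2 (1 mol %), hexane, 20 °C, diffuse light
Reagents that add atoms: none
Why: Wittig olefination under base-free epoxide conditions (bromide opens the epoxide and the alkoxide formed deprotonates the salt) joins C7' to C8' without cleaving the palmitate and with the least exposure of C6' to base, and iodine-catalysed equilibration converts Z isomers into the all-E polyene.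

Step 10
Reactants: 21 (3R,3'R,6'R)-3-hydroxy-β,ε-caroten-3'-yl hexadecanoate; 22 myristoyl chloride
Product: 23 (3R,3'R,6'R)-β,ε-carotene-3,3'-diol 3-tetradecanoate 3'-hexadecanoate (target)
Conditions: pyridine (3 equiv), 4-(dimethylamino)pyridine (10 mol %), CH2Cl2, 0 → 20 °C
Reagents that add atoms: none
Why: Acylation of the only free hydroxyl by nucleophilic catalysis proceeds with retention at C3 and leaves the allylic palmitate untouched.

**Compound list**
1 | ethylene glycol | OCCO | starting material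
2 | 2,2,6-trimethyl-4H-1,3-dioxin-4-one | CC1=CC(=O)OC(C)(C)O1 | starting material
3 | ethane-1,2-diyl bis(3-oxobutanoate) | CC(=O)CC(=O)OCCOC(=O)CC(C)=O | intermediate
4 | mesityl oxide (4-methylpent-3-en-2-one) | CC(=O)C=C(C)C | starting material
5 | ethane-1,2-diyl bis(2-acetyl-3,3-dimethyl-5-oxohexanoate) (bis-Michael adduct) | CC(=O)CC(C)(C)C(C(C)=O)C(=O)OCCOC(=O)C(C(C)=O)C(C)(C)CC(C)=O | intermediate
6 | ethane-1,2-diyl bis(2,6,6-trimethyl-4-oxocyclohex-2-ene-1-carboxylate), all C1 stereoisomers | CC1=CC(=O)CC(C)(C)C1C(=O)OCCOC(=O)C1C(C)=CC(=O)CC1(C)C | intermediate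
7 | ethane-1,2-diyl bis[(4S)-4-hydroxy-2,6,6-trimethylcyclohex-2-ene-1-carboxylate], C1 epimers | O[C@@H]1C=C(C)C(C(=O)OCCOC(=O)C2C(C)=C[C@@H](O)CC2(C)C)C(C)(C)C1 | intermediate
8 | (1R,4S)-4-hydroxy-2,6,6-trimethylcyclohex-2-ene-1-carbaldehyde (cis) | O[C@@H]1C=C(C)[C@H](C=O)C(C)(C)C1 | intermediate
9 | (1S,4S)-4-hydroxy-2,6,6-trimethylcyclohex-2-ene-1-carbaldehyde (trans) | O[C@@H]1C=C(C)[C@@H](C=O)C(C)(C)C1 | intermediate
10 | palmitic acid (hexadecanoic acid) | CCCCCCCCCCCCCCCC(=O)O | starting material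
11 | (1R,4R)-4-formyl-3,5,5-trimethylcyclohex-2-en-1-yl hexadecanoate | CCCCCCCCCCCCCCCC(=O)O[C@H]1C=C(C)[C@H](C=O)C(C)(C)C1 | intermediate
12 | (4R)-4-hydroxy-2,6,6-trimethylcyclohex-1-ene-1-carbaldehyde | O[C@@H]1CC(C)=C(C=O)C(C)(C)C1 | intermediate
13 | (1R)-4-(hydroxymethyl)-3,5,5-trimethylcyclohex-3-en-1-ol | O[C@@H]1CC(C)=C(CO)C(C)(C)C1 | intermediate
14 | {[(4R)-4-hydroxy-2,6,6-trimethylcyclohex-1-en-1-yl]methyl}triphenylphosphonium bromide | O[C@@H]1CC(C)=C(C[P+](c2ccccc2)(c2ccccc2)c2ccccc2)C(C)(C)C1.[Br-] | intermediate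
15 | crocetindial, (2E,4E,6E,8E,10E,12E,14E)-2,6,11,15-tetramethylhexadeca-2,4,6,8,10,12,14-heptaenedial | O=C/C(C)=C/C=C/C(C)=C/C=C/C=C(C)/C=C/C=C(C)/C=O | starting material
16 | {[(4R)-4-hydroxy-2,6,6-trimethylcyclohex-1-en-1-yl]methylidene}triphenylphosphorane | O[C@@H]1CC(C)=C(C=P(c2ccccc2)(c2ccccc2)c2ccccc2)C(C)(C)C1 | intermediate
17 | (3R)-3-hydroxy-8'-apo-β-caroten-8'-al, all-E; (2E,4E,6E,8E,10E,12E,14E,16E)-17-[(4R)-4-hydroxy-2,6,6-trimethylcyclohex-1-en-1-yl]-2,6,11,15-tetramethylheptadeca-2,4,6,8,10,12,14,16-octaenal | O[C@@H]1CC(C)=C(/C=C/C(C)=C/C=C/C(C)=C/C=C/C=C(C)/C=C/C=C(C)/C=O)C(C)(C)C1 | intermediate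
18 | (3R)-8'-apo-β-carotene-3,8'-diol, all-E (the octaen-1-ol corresponding to 17) | O[C@@H]1CC(C)=C(/C=C/C(C)=C/C=C/C(C)=C/C=C/C=C(C)/C=C/C=C(C)/CO)C(C)(C)C1 | intermediate
19 | [(3R)-3-hydroxy-8'-apo-β-caroten-8'-yl]triphenylphosphonium bromide, all-E | O[C@@H]1CC(C)=C(/C=C/C(C)=C/C=C/C(C)=C/C=C/C=C(C)/C=C/C=C(C)/C[P+](c2ccccc2)(c2ccccc2)c2ccccc2)C(C)(C)C1.[Br-] | intermediate
20 | [(3R)-3-hydroxy-8'-apo-β-caroten-8'-ylidene]triphenylphosphorane | O[C@@H]1CC(C)=C(/C=C/C(C)=C/C=C/C(C)=C/C=C/C=C(C)/C=C/C=C(C)/C=P(c2ccccc2)(c2ccccc2)c2ccccc2)C(C)(C)C1 | intermediate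
21 | (3R,3'R,6'R)-3-hydroxy-β,ε-caroten-3'-yl hexadecanoate, all-E (lutein 3'-palmitate) | CCCCCCCCCCCCCCCC(=O)O[C@H]1C=C(C)[C@H](/C=C/C(C)=C/C=C/C(C)=C/C=C/C=C(C)/C=C/C=C(C)/C=C/C2=C(C)C[C@@H](O)CC2(C)C)C(C)(C)C1 | intermediate
22 | myristoyl chloride (tetradecanoyl chloride) | ClC(=O)CCCCCCCCCCCCC | starting material
23 | (3R,3'R,6'R)-β,ε-carotene-3,3'-diol 3-tetradecanoate 3'-hexadecanoate, all-E | CCCCCCCCCCCCCCCC(=O)O[C@H]1C=C(C)[C@H](/C=C/C(C)=C/C=C/C(C)=C/C=C/C=C(C)/C=C/C=C(C)/C=C/C2=C(C)C[C@@H](OC(=O)CCCCCCCCCCCCC)CC2(C)C)C(C)(C)C1 | target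

**Step count and risks**

Total step count: 10. Longest linear sequence: 9 (steps 1, 2, 3, 4, 6, 7, 8, 9, 10); the ε branch (steps 1–5, 9, 10) is 7.

The three steps most likely to fail:

The twofold annulation (step 2) may give a low yield, because each Michael addition builds a quaternary carbon and the aldol closure can take the other regiochemical course. The fallback sets out from 3 and returns at 6. Knoevenagel condensation of 3 with acetone (TiCl4, pyridine, THF, 0 °C) gives ethane-1,2-diyl bis(2-acetyl-3-methylbut-2-enoate) F1. Mukaiyama–Michael addition of 2-(trimethylsilyloxy)propene (TiCl4, CH2Cl2, −78 °C) then gives the bis(1,5-diketone) 5, now isolated. A separate twofold aldol condensation (pyrrolidine, AcOH, toluene, Dean–Stark) still closes both rings in one operation to 6.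

The partial ester reduction (step 4) may over-reduce to the diols. The fallback sets out from 7 and returns at 8 and 9. Aminolysis of 7 with N,O-dimethylhydroxylamine hydrochloride and i-PrMgCl (THF, −20 → 0 °C) gives (1R,4S)-4-hydroxy-N-methoxy-N,2,6,6-tetramethylcyclohex-2-ene-1-carboxamide F2 and (1S,4S)-4-hydroxy-N-methoxy-N,2,6,6-tetramethylcyclohex-2-ene-1-carboxamide F3. These are separated on silica and each is reduced with LiAlH4 (THF, −40 °C), whose chelated tetrahedral intermediate cannot be reduced further, to 8 and 9.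

The final Wittig union (step 9) uses a hindered aldehyde whose C1 centre is both allylic and α to the carbonyl, so it may epimerise or move into conjugation before it is olefinated. The fallback sets out from 11 (with 15 and 14) and returns at 21, with the polarity at the ε end reversed. NaBH4 reduces 11 to (1R,4R)-4-(hydroxymethyl)-3,5,5-trimethylcyclohex-2-en-1-yl hexadecanoate F4. Mitsunobu thioetherification with 1-phenyl-1H-tetrazole-5-thiol gives (1R,4R)-3,5,5-trimethyl-4-{[(1-phenyl-1H-tetrazol-5-yl)sulfanyl]methyl}cyclohex-2-en-1-yl hexadecanoate F5. Oxidation (H2O2, (NH4)6Mo7O24 cat., EtOH) gives (1R,4R)-3,5,5-trimethyl-4-{[(1-phenyl-1H-tetrazol-5-yl)sulfonyl]methyl}cyclohex-2-en-1-yl hexadecanoate F6. Julia–Kocienski olefination of F6 (KN(SiMe3)2, THF, −78 °C) with excess 15 gives the E-configured (1R,4R)-4-[(1E,3E,5E,7E,9E,11E,13E,15E)-3,7,12,16-tetramethyl-17-oxoheptadeca-1,3,5,7,9,11,13,15-octaen-1-yl]-3,5,5-trimethylcyclohex-2-en-1-yl hexadecanoate F7. Wittig reaction of F7 with 14 (1,2-epoxybutane, 70 °C) then gives 21, and step 8 is no longer needed.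

Further compounds
F1 | step 2 | ethane-1,2-diyl bis(2-acetyl-3-methylbut-2-enoate) | CC(=O)C(=C(C)C)C(=O)OCCOC(=O)C(C(C)=O)=C(C)C
F2 | step 4 | (1R,4S)-4-hydroxy-N-methoxy-N,2,6,6-tetramethylcyclohex-2-ene-1-carboxamide | O[C@@H]1C=C(C)[C@H](C(=O)N(C)OC)C(C)(C)C1
F3 | step 4 | (1S,4S)-4-hydroxy-N-methoxy-N,2,6,6-tetramethylcyclohex-2-ene-1-carboxamide | O[C@@H]1C=C(C)[C@@H](C(=O)N(C)OC)C(C)(C)C1
F4 | step 9 | (1R,4R)-4-(hydroxymethyl)-3,5,5-trimethylcyclohex-2-en-1-yl hexadecanoate | CCCCCCCCCCCCCCCC(=O)O[C@H]1C=C(C)[C@H](CO)C(C)(C)C1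
F5 | step 9 | (1R,4R)-3,5,5-trimethyl-4-{[(1-phenyl-1H-tetrazol-5-yl)sulfanyl]methyl}cyclohex-2-en-1-yl hexadecanoate | CCCCCCCCCCCCCCCC(=O)O[C@H]1C=C(C)[C@H](CSc2nnnn2-c2ccccc2)C(C)(C)C1
F6 | step 9 | (1R,4R)-3,5,5-trimethyl-4-{[(1-phenyl-1H-tetrazol-5-yl)sulfonyl]methyl}cyclohex-2-en-1-yl hexadecanoate | CCCCCCCCCCCCCCCC(=O)O[C@H]1C=C(C)[C@H](CS(=O)(=O)c2nnnn2-c2ccccc2)C(C)(C)C1
F7 | step 9 | (1R,4R)-4-[(1E,3E,5E,7E,9E,11E,13E,15E)-3,7,12,16-tetramethyl-17-oxoheptadeca-1,3,5,7,9,11,13,15-octaen-1-yl]-3,5,5-trimethylcyclohex-2-en-1-yl hexadecanoate | CCCCCCCCCCCCCCCC(=O)O[C@H]1C=C(C)[C@H](/C=C/C(C)=C/C=C/C(C)=C/C=C/C=C(C)/C=C/C=C(C)/C=O)C(C)(C)C1
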